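**Early pace.** Early in Wednesday's run, product forms at 9.10 mM min⁻¹. Averaged to 8.00 min, the pace is 6.51 mM min⁻¹, slower than at first, with substrate down to 16.3%. Friday's run, with 0.12 mM of free catalyst, averages 3.16 mM min⁻¹. The paces stand at 2.06 to one, the catalyst charges at 2.08 to one. Substrate differs as well, 0.070 M against 0.050 M, so this is no clean test, but I take the pace as following catalyst.

| flask | substrate | reagent | free catalyst | temperature | remark | time |
|---|---|---|---|---|---|---|
| Monday's | 0.050 M | 0.15 M | 0.25 mM | −10 °C | run made earlier |  |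
| Wednesday's | 0.070 M | 0.15 M | 0.25 mM | 5 °C | run made earlier |  |
| Sunday's | 0.11 M | 0.15 M | 0.25 mM | −10 °C | run made earlier |  |
| Friday's | 0.050 M | 0.15 M | 0.12 mM | 5 °C | run made earlier |  |
| north-west | 0.050 M | 0.150 M (fed, over 8.0 min) | 0.25 mM |  | the addition at −35 °C, then warmed to 5 °C; the feed brings no volume worth counting | 10 min |
| south | 0.050 M | 0.150 M (in portions, 5, over 8.0 min) | 0.25 mM | 5 °C | first portion at the start, last at 8.0 min | 10 min |
| north-east | 0.050 M | 0.150 M | 0.25 mM |  | everything together at the start at −35 °C, warmed to 5 °C at 8.0 min | 10 min |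
| west | 0.050 M | 0.150 M (fed, over 8.0 min) | 0.25 mM | 5 °C | all else is in the flask from the start; the feed brings no volume worth counting | 10 min |
| south-west | 0.050 M | 0.150 M | 0.25 mM | 5 °C | everything together at the start | 10 min |

| run | time / min | product / % | substrate / % |
|---|---|---|---|
| Monday's | 3.00 | 14.9 | 60.1 |
| Monday's | 6.00 | 29.5 | 35.6 |
| Monday's | 8.00 | 36.7 | 25.6 |
| Monday's | 12.0 | 50.8 | 12.0 |
| Monday's | 15.0 | 57.4 | 9.0 |
| Monday's | 20.0 | 66.5 | 5.0 |
| Wednesday's | 1.00 | 13.0 | 61.0 |
| Wednesday's | 2.50 | 29.9 | 45.7 |
| Wednesday's | 3.00 | 35.2 | 41.9 |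
| Wednesday's | 5.00 | 53.2 | 29.3 |
| Wednesday's | 6.00 | 60.2 | 23.6 |
| Wednesday's | 8.00 | 74.4 | 16.3 |
| Sunday's | 1.33 | 3.2 | 83.2 |
| Sunday's | 2.00 | 5.3 | 76.1 |
| Sunday's | 3.00 | 7.5 | 65.8 |
| Sunday's | 5.00 | 12.9 | 51.9 |
| Sunday's | 6.00 | 15.0 | 44.6 |
| Sunday's | 10.0 | 24.3 | 29.2 |
| Sunday's | 15.0 | 35.0 | 19.4 |
| Friday's | 0.667 | 5.8 | 71.0 |
| Friday's | 2.00 | 15.4 | 55.6 |
| Friday's | 4.00 | 28.7 | 47.8 |
| Friday's | 6.00 | 40.1 | 39.1 |
| Friday's | 8.00 | 50.6 | 31.5 |

(readings scatter by 0.5 percentage points)

- which flask leads in amount of product, in percent of the substrate charged ("all alike" within 1.5 percentage points) (north-west / south / north-east / west / south-west / all alike)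
- how much product is there at the end, in percent of the substrate charged: north-west
- how much product is there at the end, in percent of the substrate charged: south
- how much product is there at the end, in percent of the substrate charged: north-east
- how much product is there at the end, in percent of the substrate charged: west
- how much product is there at the end, in percent of the substrate charged: south-west



**The number.** Substrate is charged in the smaller amount, 0.050 M against 0.150 M of reagent, so I treat it as the limiting reagent. Its balance says that product made is pace times warm time, up to c(substrate). For 10 min at 5 °C, N = pace × time / c(substrate) = 1.30. N is the number of whole charges the catalyst can turn over in the warm time.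

**Reading it.** West, south and south-west have N above one, so I expect most of the charge converted, short of a slowing tail. North-west and north-east warm for 2.00 min, so N = 0.260. I count the warm stretch and leave the cold one out. That is my assumption, for no earlier run was made at −35 °C.

**One number?** No. N has no term for the feed. Reagent starts at 0.15 M in each earlier run, so the readings show no order in reagent. I rank nothing among the three warm flasks.

**The forecast.** It puts west first at 94%, south at 93%, south-west at 90%, north-west at 33% and north-east at 33%. Of the reagent order it says: “I take it as zero order in the catalytic step”.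

**The result.** South-west leads with 90.3%, then south with 82.2% and west with 80.6%. These flasks share N = 1.30, yet south-west stands 9.7 percentage points above west. North-west, at N = 0.260, gives 31.2%, and north-east gives 31.5%. South-west read at 2.5 min has N = 0.326. That flask holds 35.8% product, with 40.4% substrate still there.

    substrate + free catalyst ⇌ catalyst intermediate A (K = 13.0 L mol⁻¹, k = 140 L mol⁻¹ s⁻¹, Ea = 39.0 kJ mol⁻¹, ΔH = −66.0 kJ mol⁻¹)
    catalyst intermediate A → catalyst intermediate B (k = 4.30 s⁻¹, Ea = 69.0 kJ mol⁻¹)
    reagent + catalyst intermediate B → catalyst intermediate C (k = 15.0 L mol⁻¹ s⁻¹, Ea = 37.0 kJ mol⁻¹)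
    catalyst intermediate C → by-product + catalyst intermediate D (k = 4.10 s⁻¹, Ea = 53.0 kJ mol⁻¹)
    catalyst intermediate D → free catalyst + product (k = 4.00 s⁻¹, Ea = 72.0 kJ mol⁻¹)
    substrate ⇌ dormant form (K = 0.510, k = 0.0110 s⁻¹, Ea = 70.0 kJ mol⁻¹, ΔH = −53.0 kJ mol⁻¹)
    (constants at 5 °C)

The earlier runs and the new flask were computed for an exercise; scatter was added.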